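**Remarks on the chemistry (assumptions)**
- Decalin atoms are numbered C1–C10 (ring A = C1–C4, C5, C10; ring B = C5–C10; C11 = exocyclic CH2 on C4). α is the face of H-10 and the C5 methyl, β the opposite face.
- The (S)-configured oxazaborolidinium catalyst is assumed to deliver the diene to the enone face that leads to 9. If the α-methyl enone binds in the opposite sense, the (R)-catalyst would be used with no other change.
- Hydride reduction of 9 is assumed to give the 4β-alcohol. The C4 configuration is immaterial because C4 is re-oxidised in step 11.
- The structures underlying the plan were checked atom by atom against the target (ring sizes, substituents, all four stereodescriptors, endo/(Z) consistency of the cycloadduct). No correction was needed. The one design change is a triisopropylsilyl instead of a smaller silyl group on the diene.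

## Structural features

The target is a cis-fused decalin in which C4 carries an exocyclic methylene (C11) and C9 is joined through a CH2 group to a 2-hydroxy-5-methoxy-1,4-benzoquinone (ring C). Four contiguous stereocentres sit on ring B: quaternary C5 (methyl), C10 (H), quaternary C9 (methyl and the arylmethyl arm) and C8 (methyl), with absolute configuration 5R,8S,9R,10S. The C5 methyl, H-10, the C9 arm and H-8 lie on the α face and the C9 and C8 methyls on the β face, so the ring fusion is cis and the C8 and C9 methyls are cis to each other. The fragile groups are the 1,1-disubstituted C4=C11 alkene, which acid moves into the ring and any hydrogenation would reduce, and the hydroxyquinone, which is a vinylogous acid, an electrophile and an oxidant at once. The real difficulty is the pair of quaternary carbons C5 and C9 flanking C10, the neopentyl C9–CH2–ring C bond, and the need to tell apart C4 and C8, both of which are best reached from carbonyl groups. The key step uses the fact that quaternary C5 and C10 are cis-bonded neighbours in ring A and that C5 is attached to C4: these three atoms are the α-carbon, β-carbon and carbonyl carbon of 2-methylcyclohex-2-en-1-one, so ring A is bought intact and C6–C9 are added across its alkene as a four-carbon diene.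

## Logic of the disconnections

**22 ⇒ 20 ⇒ 19.** The free hydroxyl of ring C is traced back to a methyl ether (22 from 20 through 21) and the quinone carbonyls to two further aryl methyl ethers (20 from 19). The hydroxyquinone cannot survive ylides, enolates, hydrides or hydrogenation, whereas the symmetric arene in 19 is inert to all of them. The forward steps need an oxidant that spares C4=C11 and a hydrolysis that picks the methoxy group next to the side chain.

**19 ⇒ 18.** The C4=C11 bond is cut. The exocyclic alkene is acid- and hydrogenation-sensitive, so it is made as late as the arene allows. C4 becomes the ketone that ring A carries from its origin. The forward step is an olefination next to quaternary C5, with no epimerisable centre adjacent.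

**18 ⇒ 17 ⇒ 16 ⇒ 15 ⇒ 14.** The C8–H bond is removed (18 from 17), then C4 is taken back from ketone through alcohol 16 to silyl ether 15, and C8=CH2 to the C8 ketone of 14. The C8 stereocentre disappears and C4 and C8 are both at carbonyl level yet distinguishable. The hydrogenation is placed while C4 is sp2 so that its facial selectivity does not depend on the accidental configuration of the C4 carbinol. The forward steps need α-face delivery of hydrogen and olefination of a ketone flanked by quaternary C9.

**14 ⇒ 12 + 5.** The C9–CH2(aryl) bond is cut because C9 is α to the C8 carbonyl. This is the convergent point: it removes the second quaternary centre and separates the bicyclic ketone from the arene. The forward step needs the more substituted enolate 13 and attack on the face opposite C1.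

**5 ⇒ 4 ⇒ 1.** The C–Br bond and then the aryl–CH2 bond are cut. In 1 both ring hydrogens are equivalent and each lies between two methoxy groups, so metalation (through 2 and 3) has only one outcome.

**12 ⇒ 11 ⇒ 10 ⇒ 9.** These are functional-group changes only: the C8 ketone back to its silyl enol ether, the C4 silyl ether back to the alcohol and then to the ketone. The enol ether is the form in which C8 leaves the cycloaddition, and it masks C8 while C4 alone is reduced and protected. The forward steps need hydride, silylation and fluoride conditions that distinguish an enol silyl ether from an alkyl silyl ether.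

**9 ⇒ 7 + 8.** The C5–C6 and C9–C10 bonds are cut together. This removes ring B and the C5 and C10 stereocentres and leaves two small achiral components. The forward step needs regiocontrol (from the 2-silyloxy group), cis fusion (automatic) and absolute control (from the catalyst) with a sluggish trisubstituted enone. A triisopropylsilyl ether is chosen for 7 because it resists silyl transfer and protodesilylation under strongly Lewis-acidic conditions.

**7 ⇒ 6.** The O–Si bond is cut. The forward enolisation must give the (Z)-enol ether so that the methyl group points away from the diene.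

## Other disconnections considered

**Alternative 1:** The cut is a retro-[3,3] shift: C5–C6 is broken and C3–C8 reconnected, leading from octalone A2 back to the 2-vinylbicyclo[2.2.2]oct-5-en-2-ol A1. Forward, the potassium alkoxide of A1 (KH, 18-crown-6, THF) would undergo an anionic oxy-Cope rearrangement to the C8 enolate of A2.
- In its favour: the bicyclic frame forces a boat transition state, so the cis fusion and the quaternary C5 would follow stereospecifically under mild conditions. C9 already carries its arylmethyl group, so no enolate benzylation is needed. On these two points it is the equal or the better of the chosen plan.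
- Also better: the later C8 methylene could be hydrogenated in the presence of the trisubstituted C3=C4 alkene without protecting C4.
- Against it: A1 needs a bicyclooctenone with a fully substituted C9, a vinyl addition syn to the alkene bridge, and an external source of absolute configuration.
- Against it: A2 has an endocyclic C3=C4 alkene with a C4 methyl. The exocyclic methylene would need a contra-thermodynamic transposition of several steps.
- Comparison: the mechanism is more reliable than an enantioselective cycloaddition of a hindered enone, but the route ends at the wrong alkene isomer and is clearly longer than the 15 steps of the chosen plan.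

**Alternative 2:** The cut removes C5–C10 and C8–C9 together, leading from A4 back to the open-chain trienone A3 with an (E,E)-diene and an (E)-enone. Forward, heating in toluene or Me2AlCl at low temperature would bring about an intramolecular Diels–Alder reaction through the endo (carbonyl under diene) transition state.
- In its favour: all four stereocentres (C5, C8, C9, C10) would come from alkene geometry in one step, and the arylmethyl group is in place from the start. On stereochemical convergence it is better than the chosen plan, which sets C9 and C8 in separate operations.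
- Against it: both new bonds create quaternary carbons. The dienophile terminus is fully substituted and the diene terminus C5 carries an inward methyl that disfavours the s-cis conformation, so high temperatures and endo/exo mixtures are likely.
- Against it: absolute control would rest on relay from the C4 silyloxy centre.
- Against it: A4 has a C1 ketone that the target lacks, a C6=C7 alkene, and C4 at the wrong oxidation level. About seven steps would follow, after a trienone synthesis of comparable length.
- Comparison: structurally more elegant, mechanistically riskier, and longer.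

**Alternative 3:** The cut removes C4–C5 and C1–C10 (ring A), leading from A7 back to the 4-methyl-4-arylmethylcyclohexa-2,5-dienone A5 and the 1-silyloxybutadiene A6. Forward, the same type of chiral oxazaborolidinium salt would add A6 to one enone arm of A5, anti to the arylmethyl group.
- In its favour: A5 is achiral and short to make (dearomatising C-alkylation of a phenolate with 5), and C9 is quaternary before the key step.
- Better than the chosen plan: the dienophile has an α-vinyl C–H, the substrate type on which this catalyst family is best understood, so enantiocontrol stands on firmer ground than with 8.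
- Against it: the catalyst must choose both an enone arm and a face, and the facial choice rests on the modest size difference between CH3 and CH2Ar, so C9 is at risk.
- Against it: A7 lacks both the C5 and C8 methyls. Angular methylation at C5 would go through an enolate β to the C4 silyloxy group (elimination risk). A cuprate addition at C8, removal of the C6 carbonyl, hydrogenation of C2=C3 and C4 oxidation/methylenation would follow, at least nine steps.
- Comparison: a better-precedented key step, but weaker step economy and more stereochemical operations afterwards.

Key step: step 4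

## Route

**Step 1**
Reactants: 1 1,2,4,5-tetramethoxybenzene
Product: 4 (2,3,5,6-tetramethoxyphenyl)methanol, via 2,3,5,6-tetramethoxyphenyllithium 2 (not isolated), via lithium (2,3,5,6-tetramethoxyphenyl)methanolate 3 (not isolated)
Conditions: n-BuLi, TMEDA, THF, 0 °C → rt; (CH2O)n, −78 °C → rt; H2O
Reagents that add atoms: formaldehyde (from paraformaldehyde), C=O
Why: Directed ortho-lithiation: each ring C–H of 1 lies between two methoxy groups and both are equivalent, so one aryllithium forms; its 1,2-addition to formaldehyde should give the benzylic alcohol after aqueous quench.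

**Step 2**
Reactants: 4 (2,3,5,6-tetramethoxyphenyl)methanol
Product: 5 3-(bromomethyl)-1,2,4,5-tetramethoxybenzene
Conditions: PBr3, Et2O, 0 °C
Reagents that add atoms: phosphorus tribromide, BrP(Br)Br
Why: Alcohol-to-bromide conversion through the bromophosphite (SN2 at an electron-rich benzylic carbon); the bromide solvolyses easily and is used at once.

**Step 3**
Reactants: 6 pent-1-en-3-one
Product: 7 (Z)-(penta-1,3-dien-3-yloxy)tri(propan-2-yl)silane
Conditions: i-Pr3SiOSO2CF3, Et3N, Et2O, 0 °C → rt
Reagents that add atoms: triisopropylsilyl trifluoromethanesulfonate, CC(C)[Si](OS(=O)(=O)C(F)(F)F)(C(C)C)C(C)C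
Why: Soft enolisation (O-silylation, then deprotonation of the ethyl CH2 by Et3N) gives the 2-silyloxydiene; the (Z)-enol ether, with the methyl cis to oxygen and pointing away from the vinyl group, is the expected major isomer and the only one that reaches the s-cis geometry easily.

**Step 4**
Reactants: 8 2-methylcyclohex-2-en-1-one; 7 (Z)-(penta-1,3-dien-3-yloxy)tri(propan-2-yl)silane
Product: 9 (4aS,5R,8aR)-5,8a-dimethyl-6-{[tri(propan-2-yl)silyl]oxy}-3,4,4a,5,8,8a-hexahydronaphthalen-1(2H)-one (cis-fused; C4 ketone, C7=C8 silyl enol ether, C9 methyl β)
Conditions: (S)-3,3-diphenyl-1-(2-methylphenyl)tetrahydro-1H,3H-pyrrolo[1,2-c][1,3,2]oxazaborole (20 mol %), HN(SO2CF3)2 (17 mol %), CH2Cl2, −78 → −20 °C; Et3N quench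
Reagents that add atoms: none
Why: The N-protonated oxazaborolidine binds the carbonyl oxygen of 8 at boron and lowers the enone LUMO; the 2-silyloxydiene then adds in a concerted but strongly asynchronous [4π+2π] process in which the nucleophilic enol-ether carbon C9 bonds to the β-carbon C10 ahead of the CH2 terminus C6 closing onto the methyl-bearing α-carbon C5. The closest known reaction types are the Lewis-acid-promoted Diels–Alder addition of 2-silyloxydienes to 2-methylcycloalk-2-enones and the oxazaborolidinium-catalysed enantioselective Diels–Alder reaction of cyclic enones. Ring B is closed by an intermolecular cycloaddition that forms C5–C6 and C9–C10 on the same face of the ring alkene, so the fusion can only be cis. The relative configuration of C5 and C10 is therefore fixed by suprafacial addition, and their absolute configuration by the catalyst, whose aryl group is expected to stack under one enone face and leave the other open to the diene. C9 is set by the endo transition state with the outward methyl of the (Z)-diene (methyl cis to C1), but this centre is erased in step 8. Regiochemistry is secured by the silyloxy donor, which makes C9 the nucleophilic terminus, and is reinforced sterically because the unsubstituted terminus bonds to the quaternary carbon. The triisopropylsilyl group is chosen to suppress silyl transfer, achiral silyl-triflimide catalysis and Mukaiyama–Michael desilylation, so that the C7=C8 enol ether survives and keeps C8 distinct from C4.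

**Step 5**
Reactants: 9 (4aS,5R,8aR)-5,8a-dimethyl-6-{[tri(propan-2-yl)silyl]oxy}-3,4,4a,5,8,8a-hexahydronaphthalen-1(2H)-one
Product: 10 (1S,4aS,5R,8aR)-5,8a-dimethyl-6-{[tri(propan-2-yl)silyl]oxy}-1,2,3,4,4a,5,8,8a-octahydronaphthalen-1-ol (4β-OH)
Conditions: NaBH4, MeOH–THF, 0 °C
Reagents that add atoms: none
Why: Hydride addition to the only free carbonyl, since C8 is masked as its enol ether; axial delivery anti to the C5–C6 bond should give mainly the equatorial 4β-alcohol, a configuration that is irrelevant because C4 is re-oxidised in step 11.

**Step 6**
Reactants: 10 (1S,4aS,5R,8aR)-5,8a-dimethyl-6-{[tri(propan-2-yl)silyl]oxy}-1,2,3,4,4a,5,8,8a-octahydronaphthalen-1-ol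
Product: 11 tert-butyl{[(1S,4aS,5R,8aR)-5,8a-dimethyl-6-{[tri(propan-2-yl)silyl]oxy}-1,2,3,4,4a,5,8,8a-octahydronaphthalen-1-yl]oxy}dimethylsilane
Conditions: t-BuMe2SiOSO2CF3, 2,6-lutidine, CH2Cl2, 0 °C
Reagents that add atoms: tert-butyldimethylsilyl trifluoromethanesulfonate, CC(C)(C)[Si](C)(C)OS(=O)(=O)C(F)(F)F
Why: Silyl triflate silylation of a hindered secondary alcohol under a non-nucleophilic base; the silyl enol ether is inert here, and the resulting ether should withstand cold fluoride, strong base and the ylide.

**Step 7**
Reactants: 11 tert-butyl{[(1S,4aS,5R,8aR)-5,8a-dimethyl-6-{[tri(propan-2-yl)silyl]oxy}-1,2,3,4,4a,5,8,8a-octahydronaphthalen-1-yl]oxy}dimethylsilane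
Product: 12 (1R,4aR,5S,8aS)-5-{[tert-butyl(dimethyl)silyl]oxy}-1,4a-dimethyloctahydronaphthalen-2(1H)-one (C8 ketone)
Conditions: Bu4NF, AcOH, THF, −20 → 0 °C
Reagents that add atoms: none
Why: Fluoride cleaves the Si–O(enol) bond far faster than the hindered secondary alkyl silyl ether because an enolate is the better leaving group; acetic acid protonates the enolate as it forms, and the C9 configuration of 12 is of no consequence.

**Step 8**
Reactants: 12 (1R,4aR,5S,8aS)-5-{[tert-butyl(dimethyl)silyl]oxy}-1,4a-dimethyloctahydronaphthalen-2(1H)-one; 5 3-(bromomethyl)-1,2,4,5-tetramethoxybenzene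
Product: 14 (1S,4aR,5S,8aR)-5-{[tert-butyl(dimethyl)silyl]oxy}-1,4a-dimethyl-1-[(2,3,5,6-tetramethoxyphenyl)methyl]octahydronaphthalen-2(1H)-one, via lithium C8=C9 enolate 13 (not isolated)
Conditions: LiN(SiMe3)2 (0.95 equiv), THF, 0 °C → rt; DMPU, then 5, 0 °C → rt
Reagents that add atoms: none
Why: Enolate alkylation (SN2): equilibration through the slight excess of ketone should favour the tetrasubstituted C8=C9 lithium enolate, which is benzylated at C9; the electrophile is expected on the convex α face, anti to the C10–C1 bond of ring A (the 2,3-trans rule of cyclohexanone enolates), which places the arylmethyl group cis to H-10 and leaves the methyl β.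

**Step 9**
Reactants: 14 (1S,4aR,5S,8aR)-5-{[tert-butyl(dimethyl)silyl]oxy}-1,4a-dimethyl-1-[(2,3,5,6-tetramethoxyphenyl)methyl]octahydronaphthalen-2(1H)-one
Product: 15 tert-butyl(dimethyl){[(1S,4aS,5S,8aR)-5,8a-dimethyl-6-methylidene-5-[(2,3,5,6-tetramethoxyphenyl)methyl]decahydronaphthalen-1-yl]oxy}silane
Conditions: Ph3PCH3Br, KOt-Bu, toluene, 90 °C
Reagents that add atoms: methyltriphenylphosphonium bromide, C[P+](c1ccccc1)(c1ccccc1)c1ccccc1.[Br-]
Why: Wittig methylenation; the small non-stabilised ylide made with KOt-Bu in hot toluene is the usual answer for ketones next to a quaternary carbon, and reversible enolisation towards C7 is harmless because C9 is quaternary.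

**Step 10**
Reactants: 15 tert-butyl(dimethyl){[(1S,4aS,5S,8aR)-5,8a-dimethyl-6-methylidene-5-[(2,3,5,6-tetramethoxyphenyl)methyl]decahydronaphthalen-1-yl]oxy}silane
Product: 16 (1S,4aS,5S,8aR)-5,8a-dimethyl-6-methylidene-5-[(2,3,5,6-tetramethoxyphenyl)methyl]decahydronaphthalen-1-ol
Conditions: Bu4NF, THF, 50 °C
Reagents that add atoms: none
Why: Fluoride desilylation of the secondary silyl ether at elevated temperature; 15 contains no base-sensitive group.

**Step 11**
Reactants: 16 (1S,4aS,5S,8aR)-5,8a-dimethyl-6-methylidene-5-[(2,3,5,6-tetramethoxyphenyl)methyl]decahydronaphthalen-1-ol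
Product: 17 (4aS,5S,8aR)-5,8a-dimethyl-6-methylidene-5-[(2,3,5,6-tetramethoxyphenyl)methyl]octahydronaphthalen-1(2H)-one
Conditions: Dess–Martin periodinane, CH2Cl2, 0 °C → rt
Reagents that add atoms: none
Why: Dess–Martin oxidation of a secondary alcohol under near-neutral conditions, which should leave the 1,1-disubstituted alkene and the electron-rich arene untouched; it returns C4 to sp2 before the hydrogenation.

**Step 12**
Reactants: 17 (4aS,5S,8aR)-5,8a-dimethyl-6-methylidene-5-[(2,3,5,6-tetramethoxyphenyl)methyl]octahydronaphthalen-1(2H)-one
Product: 18 (4aS,5R,6S,8aR)-5,6,8a-trimethyl-5-[(2,3,5,6-tetramethoxyphenyl)methyl]octahydronaphthalen-1(2H)-one (8β-methyl)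
Conditions: H2 (1 atm), 10% Pd/C, EtOAc, rt
Reagents that add atoms: none
Why: Heterogeneous syn-hydrogenation: in the ring-B chair that keeps the arylmethyl group equatorial (C9 methyl axial, β), the α face of the C8 methylene is flanked only by axial hydrogens, so hydrogen should add from α and give the equatorial 8β-methyl cis to the C9 methyl; with C4 as a ketone no axial C4 substituent disfavours this chair, and the hindered ketone and the arene are not reduced at 1 atm.

**Step 13**
Reactants: 18 (4aS,5R,6S,8aR)-5,6,8a-trimethyl-5-[(2,3,5,6-tetramethoxyphenyl)methyl]octahydronaphthalen-1(2H)-one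
Product: 19 1,2,4,5-tetramethoxy-3-{[(1R,2S,4aR,8aS)-1,2,4a-trimethyl-5-methylidenedecahydronaphthalen-1-yl]methyl}benzene
Conditions: Ph3PCH3Br, KOt-Bu, toluene, 100 °C
Reagents that add atoms: methyltriphenylphosphonium bromide, C[P+](c1ccccc1)(c1ccccc1)c1ccccc1.[Br-]
Why: Wittig methylenation of the neopentyl-type C4 ketone under the same forcing conditions; neither α-carbon carries an epimerisable stereocentre (C5 is quaternary, C3 is CH2).

**Step 14**
Reactants: 19 1,2,4,5-tetramethoxy-3-{[(1R,2S,4aR,8aS)-1,2,4a-trimethyl-5-methylidenedecahydronaphthalen-1-yl]methyl}benzene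
Product: 20 2,5-dimethoxy-3-{[(1R,2S,4aR,8aS)-1,2,4a-trimethyl-5-methylidenedecahydronaphthalen-1-yl]methyl}cyclohexa-2,5-diene-1,4-dione
Conditions: (NH4)2Ce(NO3)6, MeCN–H2O, 0 °C
Reagents that add atoms: water, O
Why: Oxidative demethylation by two one-electron oxidations with tetravalent cerium: the arene radical cation is captured by water at a methoxy-bearing carbon and methanol is lost, giving the para-quinone; the two possible para pairs are equivalent by symmetry, and an isolated alkene is not expected to react in the cold.

**Step 15**
Reactants: 20 2,5-dimethoxy-3-{[(1R,2S,4aR,8aS)-1,2,4a-trimethyl-5-methylidenedecahydronaphthalen-1-yl]methyl}cyclohexa-2,5-diene-1,4-dione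
Product: 22 2-hydroxy-5-methoxy-3-{[(1R,2S,4aR,8aS)-1,2,4a-trimethyl-5-methylidenedecahydronaphthalen-1-yl]methyl}cyclohexa-2,5-diene-1,4-dione, via potassium quinonoxide 21 (not isolated)
Conditions: KOH, MeOH–H2O, rt; then 1 M HCl
Reagents that add atoms: potassium hydroxide, [K+].[OH-]
Why: Addition–elimination of hydroxide at a vinylogous ester; the methoxy group next to the bulky side chain is twisted out of conjugation and is expected to be the one displaced, and ionisation of the product to 21 should protect it from a second hydrolysis until acidification.

## Compound list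

1 | 1,2,4,5-tetramethoxybenzene | COc1cc(OC)c(OC)cc1OC | starting material
2 | 2,3,5,6-tetramethoxyphenyllithium | [Li]c1c(OC)c(OC)cc(OC)c1OC | intermediate
3 | lithium (2,3,5,6-tetramethoxyphenyl)methanolate | [Li+].[O-]Cc1c(OC)c(OC)cc(OC)c1OC | intermediate
4 | (2,3,5,6-tetramethoxyphenyl)methanol | OCc1c(OC)c(OC)cc(OC)c1OC | intermediate
5 | 3-(bromomethyl)-1,2,4,5-tetramethoxybenzene | BrCc1c(OC)c(OC)cc(OC)c1OC | intermediate
6 | pent-1-en-3-one | C=CC(=O)CC | starting material
7 | (Z)-(penta-1,3-dien-3-yloxy)tri(propan-2-yl)silane | C=C/C(O[Si](C(C)C)(C(C)C)C(C)C)=C/C | intermediate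
8 | 2-methylcyclohex-2-en-1-one | CC1=CCCCC1=O | starting material
9 | cis-fused cycloadduct: C4 ketone, C7=C8 triisopropylsilyl enol ether, C5 methyl α, H-10 α, C9 methyl β | O=C1CCC[C@H]2[C@@H](C)C(O[Si](C(C)C)(C(C)C)C(C)C)=CC[C@@]12C | intermediate
10 | 4β-alcohol of 9 | O[C@H]1CCC[C@H]2[C@@H](C)C(O[Si](C(C)C)(C(C)C)C(C)C)=CC[C@@]12C | intermediate
11 | 4β-tert-butyldimethylsilyl ether of 10 | CC(C)(C)[Si](C)(C)O[C@H]1CCC[C@H]2[C@@H](C)C(O[Si](C(C)C)(C(C)C)C(C)C)=CC[C@@]12C | intermediate
12 | C8 ketone with 4β-silyloxy group and C9 methyl β | CC(C)(C)[Si](C)(C)O[C@H]1CCC[C@H]2[C@@H](C)C(=O)CC[C@@]12C | intermediate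
13 | lithium C8=C9 enolate of 12 | CC(C)(C)[Si](C)(C)O[C@H]1CCC[C@H]2C(C)=C([O-])CC[C@@]12C.[Li+] | intermediate
14 | C9-benzylated ketone: arylmethyl α, C9 methyl β, C8 ketone, 4β-silyloxy | CC(C)(C)[Si](C)(C)O[C@H]1CCC[C@H]2[C@](C)(Cc3c(OC)c(OC)cc(OC)c3OC)C(=O)CC[C@@]12C | intermediate
15 | C8 methylidene compound, 4β-silyloxy | CC(C)(C)[Si](C)(C)O[C@H]1CCC[C@H]2[C@](C)(Cc3c(OC)c(OC)cc(OC)c3OC)C(=C)CC[C@@]12C | intermediate
16 | C8 methylidene 4β-alcohol | O[C@H]1CCC[C@H]2[C@](C)(Cc3c(OC)c(OC)cc(OC)c3OC)C(=C)CC[C@@]12C | intermediate
17 | C8 methylidene C4 ketone | O=C1CCC[C@H]2[C@](C)(Cc3c(OC)c(OC)cc(OC)c3OC)C(=C)CC[C@@]12C | intermediate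
18 | C4 ketone with 8β-methyl | O=C1CCC[C@H]2[C@](C)(Cc3c(OC)c(OC)cc(OC)c3OC)[C@@H](C)CC[C@@]12C | intermediate
19 | C4 methylidene tetramethoxyarene | C=C1CCC[C@H]2[C@](C)(Cc3c(OC)c(OC)cc(OC)c3OC)[C@@H](C)CC[C@@]12C | intermediate
20 | 2,5-dimethoxyquinone | C=C1CCC[C@H]2[C@](C)(CC3=C(OC)C(=O)C=C(OC)C3=O)[C@@H](C)CC[C@@]12C | intermediate
21 | potassium salt of 22 | C=C1CCC[C@H]2[C@](C)(CC3=C([O-])C(=O)C=C(OC)C3=O)[C@@H](C)CC[C@@]12C.[K+] | intermediate
22 | 2-hydroxy-5-methoxy-3-{[(1R,2S,4aR,8aS)-1,2,4a-trimethyl-5-methylidenedecahydronaphthalen-1-yl]methyl}cyclohexa-2,5-diene-1,4-dione | C=C1CCC[C@H]2[C@](C)(CC3=C(O)C(=O)C=C(OC)C3=O)[C@@H](C)CC[C@@]12C | target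

## Step count and least certain steps

Total: 15 steps. Longest linear sequence: 13 steps (steps 3–15, from 6; 8 enters at step 4). The arene fragment 5 is made in 2 steps and joins at step 8.

**Step 4 (key step).**
- What may go wrong: low reactivity of the trisubstituted enone at the temperatures the catalyst tolerates.
- What may go wrong: poor or reversed facial selectivity, because 8 has no α-vinyl C–H to anchor it on the catalyst in the usual way.
- What may go wrong: loss of the enol ether by silyl transfer or a stepwise Mukaiyama–Michael pathway.
- Fallback (from 7 and 8, returning at 10): run the cycloaddition without a chiral catalyst (HN(SO2CF3)2, 2 mol %, CH2Cl2, −78 °C), which would give 9 together with its enantiomer, ent-cycloadduct F1. Reduction as in step 5 would give 10 with the enantiomeric alcohol F2. Esterification with (S)-2-methoxy-2-phenylacetic acid (DCC, DMAP) would give the diastereomeric esters, the (S)-O-methylmandelate of 10 F3 and the (S)-O-methylmandelate of the enantiomer F4. These are separated by chromatography or crystallisation, and LiAlH4 cleavage of F3 returns 10.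

**Step 8.**
- What may go wrong: alkylation at the less hindered C7 through the minor enolate, or double alkylation, because the C9 enolate carbon is crowded.
- What may go wrong: incomplete facial selectivity. In one ring-B half-chair the α face suffers a 1,3-interaction with the axial C5 methyl, and the axial 4β-silyloxy group disfavours the other half-chair.
- Fallback (from 12, returning at 14): convert 12 with Me3SiCl, NaI and Et3N in MeCN into the thermodynamic C8=C9 trimethylsilyl enol ether F5 and purify it free of its regioisomer. Cleave it with MeLi in THF to regenerate 13 regiospecifically under non-equilibrating conditions, then alkylate with 5 in the presence of DMPU.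

**Step 12.**
- What may go wrong: hydrogen delivery to the β face if the other chair reacts, or palladium-induced migration of the alkene into the ring before reduction.
- Fallback (from 17, returning at 18): change the stereocontrol principle from surface syn-addition to stepwise hydrogen-atom transfer, using tris(2,2,6,6-tetramethylheptane-3,5-dionato)manganese, PhSiH3 and t-BuOOH in i-PrOH. The tertiary C8 radical should take up its second hydrogen axially and give the thermodynamically preferred equatorial 8β-methyl. No new compound is involved.

**Step 13.**
- What may go wrong: enolisation towards C3 instead of addition, or very slow addition at the carbonyl next to quaternary C5.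
- Fallback (from 18, returning at 19): two-stage Peterson olefination. Me3SiCH2Li with CeCl3 in THF at −78 °C should add to the carbonyl without enolisation to give the β-hydroxysilane F6, and KH in THF then eliminates silanolate to give 19.

**Step 15.**
- What may go wrong: hydrolysis of the wrong methoxy group or of both, since the regiochemistry rests on a steric twist and not on a strong electronic bias.
- Fallback (from 20, returning at 22): hydrolyse both methoxy groups (KOH, aqueous dioxane, 60 °C, then acid) to the 2,5-dihydroxyquinone F7. Then form one methyl ether by acid-catalysed exchange in methanol (camphorsulfonic acid, rt; a vinylogous Fischer esterification), which should take the unhindered hydroxyl next to the ring C–H.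

## Further compounds

F1 | step 4 | ent-cycloadduct (enantiomer of 9) | O=C1CCC[C@@H]2[C@H](C)C(O[Si](C(C)C)(C(C)C)C(C)C)=CC[C@]12C
F2 | step 4 | enantiomer of alcohol 10 | O[C@@H]1CCC[C@@H]2[C@H](C)C(O[Si](C(C)C)(C(C)C)C(C)C)=CC[C@]12C
F3 | step 4 | (S)-O-methylmandelate of 10 | CO[C@H](C(=O)O[C@H]1CCC[C@H]2[C@@H](C)C(O[Si](C(C)C)(C(C)C)C(C)C)=CC[C@@]12C)c3ccccc3
F4 | step 4 | (S)-O-methylmandelate of the enantiomer of 10 | CO[C@H](C(=O)O[C@@H]1CCC[C@@H]2[C@H](C)C(O[Si](C(C)C)(C(C)C)C(C)C)=CC[C@]12C)c3ccccc3
F5 | step 8 | C8=C9 trimethylsilyl enol ether of 12 | CC(C)(C)[Si](C)(C)O[C@H]1CCC[C@H]2C(C)=C(O[Si](C)(C)C)CC[C@@]12C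
F0 | step 12 | none | none
F6 | step 13 | C4 tertiary alcohol bearing a (trimethylsilyl)methyl group (either C4 epimer) | C[Si](C)(C)CC1(O)CCC[C@H]2[C@](C)(Cc3c(OC)c(OC)cc(OC)c3OC)[C@@H](C)CC[C@@]12C
F7 | step 15 | 2,5-dihydroxyquinone analogue of 22 | C=C1CCC[C@H]2[C@](C)(CC3=C(O)C(=O)C=C(O)C3=O)[C@@H](C)CC[C@@]12C
A1 | alternative 1 | 2-ethenyl-3,5,6-trimethyl-3-[(2,3,5,6-tetramethoxyphenyl)methyl]bicyclo[2.2.2]oct-5-en-2-ol (vinyl syn to the alkene bridge) | C=C[C@]1(O)[C@H]2CC[C@H](C(C)=C2C)[C@]1(C)Cc3c(OC)c(OC)cc(OC)c3OC
A2 | alternative 1 | cis-fused octalone with C8 ketone, C3=C4 alkene, quaternary C5 and C9 | CC1=CCC[C@H]2[C@](C)(Cc3c(OC)c(OC)cc(OC)c3OC)C(=O)CC[C@@]12C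
A3 | alternative 2 | open-chain trienone with (E)-enone, (E,E)-diene and C4 silyl ether | CC(C)(C)[Si](C)(C)O[C@H](CCC(=O)/C=C(\C)Cc1c(OC)c(OC)cc(OC)c1OC)/C(C)=C/C=C/C
A4 | alternative 2 | cis-fused octalone with C1 ketone, C4 silyl ether, C6=C7 alkene | CC(C)(C)[Si](C)(C)O[C@@H]1CCC(=O)[C@H]2[C@](C)(Cc3c(OC)c(OC)cc(OC)c3OC)[C@@H](C)C=C[C@@]12C
A5 | alternative 3 | 4-methyl-4-[(2,3,5,6-tetramethoxyphenyl)methyl]cyclohexa-2,5-dien-1-one | CC1(Cc2c(OC)c(OC)cc(OC)c2OC)C=CC(=O)C=C1
A6 | alternative 3 | (E)-(buta-1,3-dien-1-yloxy)(tert-butyl)dimethylsilane | C=C/C=C/O[Si](C)(C)C(C)(C)C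
A7 | alternative 3 | cis-fused bicyclic enone with C4 silyl ether, C2=C3 and C7=C8 alkenes, C6 ketone | CC(C)(C)[Si](C)(C)O[C@H]1C=CC[C@H]2[C@](C)(Cc3c(OC)c(OC)cc(OC)c3OC)C=CC(=O)[C@@H]12
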